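**Retrosynthetic overview**

1. Structure read from the SMILES: one ten-membered carbocycle (germacrane numbering), both ring alkenes Z (ring bonds cis), C6–OH (S), C7–iPr (S), C8–O-vanilloyl (R); the isopropyl group is anti to both oxygens and the two oxygens are 1,3-syn.
2. Target ⇐ deacetylation and desilylation of the protected macrocycle; the ring (the only one formed) is closed last by ring-closing metathesis at C1=C10.
3. Metathesis substrate ⇐ esterification of the only free hydroxyl (O8) with O-acetylvanillic acid ⇐ catalyst-controlled methallylboration of an aldehyde (C8–C9 bond, C8 stereocenter).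
4. Aldehyde ⇐ new IDPi-catalysed Mukaiyama cross-aldol of the isovaleraldehyde enolsilane with a Z-enal (C6–C7 bond, C6 and C7 stereocenters; O6 is born silylated, so the ester can only go to O8).
5. Z-enal (C4=C5 geometry) ⇐ Negishi coupling of (Z)-3-iodobut-2-en-1-ol with butenylzinc bromide, then oxidation.

Assumption: compounds 1, 2, 8 and 11 are taken as catalogue items; germacrane numbering (C6 free carbinol, C7 isopropyl carbon, C8 acyloxy carbon) is used in the comments.

Abbreviations: IDPi = chiral imidodiphosphorimidate Brønsted acid HN[P(=NSO2CF3)(BINOL-O,O′)]2 built from 3,3′-bis[3,5-bis(trifluoromethyl)phenyl]-BINOL; TRIP = 3,3′-bis(2,4,6-triisopropylphenyl)-1,1′-binaphthyl-2,2′-diyl hydrogen phosphate.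

**Route**

Step 1
Reactants: 1 (2Z)-3-iodobut-2-en-1-ol; 2 but-3-en-1-ylzinc bromide
Product: 3 (2Z)-3-methylhepta-2,6-dien-1-ol
Conditions: Pd(OAc)2 (2 mol %), SPhos (4 mol %), THF, 25 °C
Reagents that add atoms: none
Why: Negishi sp2–sp3 cross-coupling goes with retention of the vinyl iodide geometry, and the alkylzinc halide tolerates the free hydroxyl under Pd/SPhos catalysis, so the chain ends up cis to CH2OH (neryl-type Z alkene).

Step 2
Reactants: 3 (2Z)-3-methylhepta-2,6-dien-1-ol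
Product: 4 (2Z)-3-methylhepta-2,6-dienal
Conditions: TEMPO (10 mol %), PhI(OAc)2, CH2Cl2, 23 °C
Reagents that add atoms: none
Why: Oxoammonium (TEMPO) oxidation of the allylic alcohol stops at the aldehyde under near-neutral conditions, so the Z enal is not isomerised (the nerol-to-neral case).

Step 3
Reactants: 5 3-methylbutanal
Product: 6 triethyl{[(1Z)-3-methylbut-1-en-1-yl]oxy}silane
Conditions: Et3SiCl, NaI, Et3N, MeCN, 23 °C; distillation
Reagents that add atoms: chlorotriethylsilane CC[Si](Cl)(CC)CC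
Why: Soft enolisation and O-silylation with Et3SiI made in situ gives the aldehyde silyl enol ether, with the Z isomer expected to predominate and to be enriched by distillation.

Step 4
Reactants: 4 (2Z)-3-methylhepta-2,6-dienal; 6 triethyl{[(1Z)-3-methylbut-1-en-1-yl]oxy}silane
Product: 7 (2S,3S,4Z)-5-methyl-2-(propan-2-yl)-3-[(triethylsilyl)oxy]nona-4,8-dienal
Conditions: IDPi (2 mol %, the antipode that furnishes (2S,3S)-7), 6 (1.5 equiv), toluene, −78 °C
Reagents that add atoms: none
Why: Proposed new method: the IDPi is silylated by 6 to a silylium/chiral-anion pair that activates the enal as an O-silyl oxocarbenium ion inside the confined pocket; 6 attacks the Re face of C=O through an open transition state (1,2-addition, because the β-carbon is fully substituted) to give the anti (2S,3S) adduct, the Et3Si group ends on O6, the α-branched product is too bulky to react again, and −78 °C is meant to keep the Z enal from isomerising; the closest known reaction type is the IDPi-catalysed Mukaiyama single aldolisation of acetaldehyde and propionaldehyde enolsilanes with simple aldehydes, not shown for a β-branched enolsilane or a Z β,β-disubstituted enal.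

Step 5
Reactants: 7 (2S,3S,4Z)-5-methyl-2-(propan-2-yl)-3-[(triethylsilyl)oxy]nona-4,8-dienal; 8 4,4,5,5-tetramethyl-2-(2-methylprop-2-en-1-yl)-1,3,2-dioxaborolane
Product: 10 (4R,5R,6S,7Z)-2,8-dimethyl-5-(propan-2-yl)-6-[(triethylsilyl)oxy]dodeca-1,7,11-trien-4-ol, via pinacol borate ester 9 (not isolated)
Conditions: (R)-TRIP (5 mol %), 4 Å MS, toluene, −30 °C; aq. NaHCO3 work-up
Reagents that add atoms: none
Why: Chiral-phosphoric-acid-catalysed allylboration through a closed chair transition state (acid bound to the boronate oxygen and the formyl hydrogen) delivers the methallyl group to the Re face of the aldehyde, setting the 8R carbinol anti to the isopropyl group and 1,3-syn to O6 under catalyst control.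

Step 6
Reactants: 10 (4R,5R,6S,7Z)-2,8-dimethyl-5-(propan-2-yl)-6-[(triethylsilyl)oxy]dodeca-1,7,11-trien-4-ol; 11 4-(acetyloxy)-3-methoxybenzoic acid
Product: 12 (4R,5R,6S,7Z)-2,8-dimethyl-5-(propan-2-yl)-6-[(triethylsilyl)oxy]dodeca-1,7,11-trien-4-yl 4-(acetyloxy)-3-methoxybenzoate
Conditions: N,N′-diisopropylcarbodiimide, DMAP (0.3 equiv), CH2Cl2, 0 to 25 °C
Reagents that add atoms: none
Why: Steglich esterification of the only free hydroxyl places the vanillate on O8 with retention; catalytic DMAP at this temperature should neither transfer the aryl acetate nor move the silyl group.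

Step 7
Reactants: 12 (4R,5R,6S,7Z)-2,8-dimethyl-5-(propan-2-yl)-6-[(triethylsilyl)oxy]dodeca-1,7,11-trien-4-yl 4-(acetyloxy)-3-methoxybenzoate
Product: 13 (1R,3Z,7Z,9S,10R)-3,7-dimethyl-10-(propan-2-yl)-9-[(triethylsilyl)oxy]cyclodeca-3,7-dien-1-yl 4-(acetyloxy)-3-methoxybenzoate
Conditions: second-generation Hoveyda–Grubbs catalyst RuCl2(H2IMes)(=CH-C6H4-2-OiPr) (10 mol %), toluene (1 mM), 80 °C, Ar purge
Reagents that add atoms: none
Why: Ring-closing metathesis: ruthenium loads on the terminal vinyl group and closes onto the 1,1-disubstituted alkene; the trisubstituted alkene in a ten-membered ring is expected with the ring bonds cis (Z), and the hindered C4=C5 alkene stays out.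

Step 8
Reactants: 13 (1R,3Z,7Z,9S,10R)-3,7-dimethyl-10-(propan-2-yl)-9-[(triethylsilyl)oxy]cyclodeca-3,7-dien-1-yl 4-(acetyloxy)-3-methoxybenzoate
Product: 15 (1R,3Z,7Z,9S,10S)-9-hydroxy-3,7-dimethyl-10-(propan-2-yl)cyclodeca-3,7-dien-1-yl 4-hydroxy-3-methoxybenzoate, via phenol silyl ether 14 (not isolated)
Conditions: pyrrolidine, THF, 0 °C; then HF·pyridine, pyridine, THF, 0 °C
Reagents that add atoms: none
Why: Aminolysis of the activated aryl acetate is much faster than attack on the hindered secondary benzoate and is done while O6 is still silylated (no 1,3-acyl migration possible); buffered fluoride desilylation then frees the allylic C6–OH without base, leaving the three stereocenters and both Z alkenes untouched.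

**Compound list**

1 | (2Z)-3-iodobut-2-en-1-ol | OC/C=C(/C)I | starting material
2 | but-3-en-1-ylzinc bromide | C=CCC[Zn]Br | starting material
3 | (2Z)-3-methylhepta-2,6-dien-1-ol | OC/C=C(/C)CCC=C | intermediate
4 | (2Z)-3-methylhepta-2,6-dienal | O=C/C=C(/C)CCC=C | intermediate
5 | 3-methylbutanal | CC(C)CC=O | starting material
6 | triethyl{[(1Z)-3-methylbut-1-en-1-yl]oxy}silane | CC(C)/C=C\O[Si](CC)(CC)CC | intermediate
7 | (2S,3S,4Z)-5-methyl-2-(propan-2-yl)-3-[(triethylsilyl)oxy]nona-4,8-dienal | C=CCC/C(C)=C\[C@H](O[Si](CC)(CC)CC)[C@@H](C=O)C(C)C | intermediate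
8 | 4,4,5,5-tetramethyl-2-(2-methylprop-2-en-1-yl)-1,3,2-dioxaborolane | CC(=C)CB1OC(C)(C)C(C)(C)O1 | starting material
9 | 2-{[(4R,5R,6S,7Z)-2,8-dimethyl-5-(propan-2-yl)-6-[(triethylsilyl)oxy]dodeca-1,7,11-trien-4-yl]oxy}-4,4,5,5-tetramethyl-1,3,2-dioxaborolane | C=CCC/C(C)=C\[C@H](O[Si](CC)(CC)CC)[C@@H]([C@H](OB1OC(C)(C)C(C)(C)O1)CC(C)=C)C(C)C | intermediate
10 | (4R,5R,6S,7Z)-2,8-dimethyl-5-(propan-2-yl)-6-[(triethylsilyl)oxy]dodeca-1,7,11-trien-4-ol | C=CCC/C(C)=C\[C@H](O[Si](CC)(CC)CC)[C@@H]([C@H](O)CC(C)=C)C(C)C | intermediate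
11 | 4-(acetyloxy)-3-methoxybenzoic acid | CC(=O)Oc1ccc(cc1OC)C(=O)O | starting material
12 | (4R,5R,6S,7Z)-2,8-dimethyl-5-(propan-2-yl)-6-[(triethylsilyl)oxy]dodeca-1,7,11-trien-4-yl 4-(acetyloxy)-3-methoxybenzoate | C=CCC/C(C)=C\[C@H](O[Si](CC)(CC)CC)[C@@H]([C@H](OC(=O)c1ccc(OC(C)=O)c(OC)c1)CC(C)=C)C(C)C | intermediate
13 | (1R,3Z,7Z,9S,10R)-3,7-dimethyl-10-(propan-2-yl)-9-[(triethylsilyl)oxy]cyclodeca-3,7-dien-1-yl 4-(acetyloxy)-3-methoxybenzoate | CC(=O)Oc1ccc(cc1OC)C(=O)O[C@@H]2C/C(C)=C\CC/C(C)=C\[C@H](O[Si](CC)(CC)CC)[C@@H]2C(C)C | intermediate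
14 | (1R,3Z,7Z,9S,10R)-3,7-dimethyl-10-(propan-2-yl)-9-[(triethylsilyl)oxy]cyclodeca-3,7-dien-1-yl 4-hydroxy-3-methoxybenzoate | COc1cc(C(=O)O[C@@H]2C/C(C)=C\CC/C(C)=C\[C@H](O[Si](CC)(CC)CC)[C@@H]2C(C)C)ccc1O | intermediate
15 | (1R,3Z,7Z,9S,10S)-9-hydroxy-3,7-dimethyl-10-(propan-2-yl)cyclodeca-3,7-dien-1-yl 4-hydroxy-3-methoxybenzoate | COc1cc(C(=O)O[C@@H]2C/C(C)=C\CC/C(C)=C\[C@H](O)[C@@H]2C(C)C)ccc1O | target

**Step count**

Total steps: 8. Longest linear sequence: 7 (steps 1, 2, 4, 5, 6, 7, 8; step 3 is a one-step branch).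

**Three steps most likely to fail**

Step 4 (the new aldol). Risks are Z to E isomerisation of the silylium-activated enal, a syn/anti ratio that depends on the enolsilane geometry and the catalyst pocket, and low conversion with the β-branched enolsilane. The fallback uses known chemistry, sets out from 4 and comes back at 7. tert-Butyl 3-methylbutanoate is enolised (LiN(iPr)2, THF, −78 °C) and silylated with TBSCl to the silyl ketene acetal F1. F1 and 4 are combined under Lewis-base catalysis (SiCl4, chiral binaphthyldiamine-derived bisphosphoramide, CH2Cl2, −78 °C), an anti-selective aldol that works best with conjugated aldehydes. This gives the trichlorosilyl aldolate F2 and, after aqueous NaHCO3/KF, the anti hydroxy ester F3. Silylation (Et3SiOTf, 2,6-lutidine) gives the silyl ether ester F4. Reduction with i-Bu2AlH gives the primary alcohol F5, and Dess–Martin oxidation (NaHCO3 buffer) gives 7.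

Step 5 (methallylboration). The wanted 8R carbinol is the anti-Felkin, 1,3-syn isomer, so the catalyst must override the substrate and the diastereomer ratio may be modest. The fallback sets out from 7 and comes back at 12. Substrate-controlled Hosomi–Sakurai addition of 2-methylallyltrimethylsilane (BF3·OEt2, CH2Cl2, −78 °C), where Felkin and 1,3-anti induction reinforce each other, gives the C4-epimeric alcohol F6. Mitsunobu esterification of F6 with 11 (PPh3, diisopropyl azodicarboxylate, toluene, 0 °C) inverts C4 and gives 12 directly.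

Step 7 (ring-closing metathesis). A trisubstituted alkene in a ten-membered carbocycle is hard to close; dimers or no reaction are possible. The fallback closes the ring by a cross-coupling at C1–C2 with both alkene geometries fixed beforehand; it sets out from 1 and comes back at 13.
- Negishi coupling of 1 with CH2=CHZnBr (Pd(OAc)2, SPhos) gives the dienol F7, and TEMPO/PhI(OAc)2 gives the dienal F8.
- The aldol of step 4 with 6 gives the dienyl aldehyde F9.
- (R)-TRIP-catalysed propargylation with allenylboronic acid pinacol ester gives the pinacol borate F10 and, on work-up, the homopropargylic alcohol F11.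
- Hydroxyl-directed anti-carboalumination (AlMe3, Cp2ZrCl2, CH2Cl2, then warming to isomerise through the aluminium alkoxide chelate) followed by I2 gives the Z iodoalkene F12.
- Steglich esterification with 11 gives the ester F13.
- 9-BBN adds to the terminal vinyl group of the diene to give the alkylborane F14, which closes the ring by intramolecular B-alkyl Suzuki–Miyaura coupling (PdCl2(dppf), AsPh3, Cs2CO3, DMF/THF/H2O, high dilution) to give 13.

**Further compounds**

F1 | step 4 | tert-butyl[(1-tert-butoxy-3-methylbut-1-en-1-yl)oxy]dimethylsilane (E/Z mixture) | CC(C)C=C(OC(C)(C)C)O[Si](C)(C)C(C)(C)C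
F2 | step 4 | tert-butyl (2S,3S,4Z)-5-methyl-2-(propan-2-yl)-3-[(trichlorosilyl)oxy]nona-4,8-dienoate | C=CCC/C(C)=C\[C@H](O[Si](Cl)(Cl)Cl)[C@@H](C(=O)OC(C)(C)C)C(C)C
F3 | step 4 | tert-butyl (2S,3S,4Z)-3-hydroxy-5-methyl-2-(propan-2-yl)nona-4,8-dienoate | C=CCC/C(C)=C\[C@H](O)[C@@H](C(=O)OC(C)(C)C)C(C)C
F4 | step 4 | tert-butyl (2S,3S,4Z)-5-methyl-2-(propan-2-yl)-3-[(triethylsilyl)oxy]nona-4,8-dienoate | C=CCC/C(C)=C\[C@H](O[Si](CC)(CC)CC)[C@@H](C(=O)OC(C)(C)C)C(C)C
F5 | step 4 | (2R,3S,4Z)-5-methyl-2-(propan-2-yl)-3-[(triethylsilyl)oxy]nona-4,8-dien-1-ol | C=CCC/C(C)=C\[C@H](O[Si](CC)(CC)CC)[C@@H](CO)C(C)C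
F6 | step 5 | (4S,5R,6S,7Z)-2,8-dimethyl-5-(propan-2-yl)-6-[(triethylsilyl)oxy]dodeca-1,7,11-trien-4-ol | C=CCC/C(C)=C\[C@H](O[Si](CC)(CC)CC)[C@@H]([C@@H](O)CC(C)=C)C(C)C
F7 | step 7 | (2Z)-3-methylpenta-2,4-dien-1-ol | OC/C=C(/C)C=C
F8 | step 7 | (2Z)-3-methylpenta-2,4-dienal | O=C/C=C(/C)C=C
F9 | step 7 | (2S,3S,4Z)-5-methyl-2-(propan-2-yl)-3-[(triethylsilyl)oxy]hepta-4,6-dienal | C=C/C(C)=C\[C@H](O[Si](CC)(CC)CC)[C@@H](C=O)C(C)C
F10 | step 7 | 2-{[(4R,5R,6S,7Z)-8-methyl-5-(propan-2-yl)-6-[(triethylsilyl)oxy]deca-7,9-dien-1-yn-4-yl]oxy}-4,4,5,5-tetramethyl-1,3,2-dioxaborolane | C=C/C(C)=C\[C@H](O[Si](CC)(CC)CC)[C@@H]([C@H](OB1OC(C)(C)C(C)(C)O1)CC#C)C(C)C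
F11 | step 7 | (4R,5R,6S,7Z)-8-methyl-5-(propan-2-yl)-6-[(triethylsilyl)oxy]deca-7,9-dien-1-yn-4-ol | C=C/C(C)=C\[C@H](O[Si](CC)(CC)CC)[C@@H]([C@H](O)CC#C)C(C)C
F12 | step 7 | (1Z,4R,5R,6S,7Z)-1-iodo-2,8-dimethyl-5-(propan-2-yl)-6-[(triethylsilyl)oxy]deca-1,7,9-trien-4-ol | C=C/C(C)=C\[C@H](O[Si](CC)(CC)CC)[C@@H]([C@H](O)C/C(C)=C\I)C(C)C
F13 | step 7 | (1Z,4R,5R,6S,7Z)-1-iodo-2,8-dimethyl-5-(propan-2-yl)-6-[(triethylsilyl)oxy]deca-1,7,9-trien-4-yl 4-(acetyloxy)-3-methoxybenzoate | C=C/C(C)=C\[C@H](O[Si](CC)(CC)CC)[C@@H]([C@H](OC(=O)c1ccc(OC(C)=O)c(OC)c1)C/C(C)=C\I)C(C)C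
F14 | step 7 | (1Z,4R,5R,6S,7Z)-10-(9-borabicyclo[3.3.1]nonan-9-yl)-1-iodo-2,8-dimethyl-5-(propan-2-yl)-6-[(triethylsilyl)oxy]deca-1,7-dien-4-yl 4-(acetyloxy)-3-methoxybenzoate | C1CC2CCCC(C1)B2CC/C(C)=C\[C@H](O[Si](CC)(CC)CC)[C@@H]([C@H](OC(=O)c1ccc(OC(C)=O)c(OC)c1)C/C(C)=C\I)C(C)C
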